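**Retrosynthetic overview**
- C40 = C15 (acetylenic) + C10 + C15 (7',8'-dihydro): two Wittig olefinations on 2,7-dimethylocta-2,4,6-trienedial form C11=C12, then C11'=C12'.
- Both C15 units come from one enol triflate of O-silylated (4R,6R)-actinol, which supplies C3 and C3' (both R) from the chiral pool.
- Acetylenic half: C6–C7 by Sonogashira coupling of the triflate with (E)-3-methylpent-2-en-4-yn-1-ol (9E is bought).
- Dihydro half, key step: C6'–C7' by Pd-catalysed ring-opening coupling of 1-methylcyclopropanol with the same triflate. The cyclopropanol acts as a ketone homoenolate (β-acyl carbanion) and bonds to the former carbonyl carbon. 9'E is then fixed by syn-methylalumination of the derived alkyne.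
- Ring order: no ring is formed. Both six-membered rings are carried in from actinol; only their C5=C6 alkene is installed, at the enol triflate stage.

Assumption: (4R,6R)-actinol, 1-methylcyclopropanol, (E)-3-methylpent-2-en-4-yn-1-ol and the C10 dialdehyde are purchased; positions are cited in carotenoid numbering (C1–C15, C1'–C15').

**Step 1**
Reactants: 1 (4R,6R)-4-hydroxy-2,2,6-trimethylcyclohexan-1-one (actinol)
Product: 2 (4R,6R)-4-[(tert-butyldimethylsilyl)oxy]-2,2,6-trimethylcyclohexan-1-one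
Conditions: TBSCl, imidazole, DMF, rt
Reagents that add atoms: tert-butyldimethylsilyl chloride (TBSCl), CC(C)(C)[Si](C)(C)Cl
Why: Imidazole-promoted silylation of the secondary alcohol (silyl ether protection); neither stereocentre is touched, and C4 (R) is the future C3 and C3'.

**Step 2**
Reactants: 2 (4R,6R)-4-[(tert-butyldimethylsilyl)oxy]-2,2,6-trimethylcyclohexan-1-one
Product: 4 (4R)-4-[(tert-butyldimethylsilyl)oxy]-2,6,6-trimethylcyclohex-1-en-1-yl trifluoromethanesulfonate, via lithium enolate 3 (not isolated)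
Conditions: LiN(i-Pr)2, THF, −78 → 0 °C; PhNTf2, 0 °C → rt
Reagents that add atoms: N-phenylbis(trifluoromethanesulfonimide) (PhNTf2), O=S(=O)(N(c1ccccc1)S(=O)(=O)C(F)(F)F)C(F)(F)F
Why: Enol triflate formation: with C2 quaternary the ketone can enolise only toward C6, so O-triflation of the lithium enolate gives the tetrasubstituted ring alkene (future C5=C6 and C5'=C6') regiospecifically, erasing the C6 centre and leaving C4 (R) intact.

**Step 3 (key step)**
Reactants: 4 (4R)-4-[(tert-butyldimethylsilyl)oxy]-2,6,6-trimethylcyclohex-1-en-1-yl trifluoromethanesulfonate; 5 1-methylcyclopropan-1-ol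
Product: 6 4-[(4R)-4-[(tert-butyldimethylsilyl)oxy]-2,6,6-trimethylcyclohex-1-en-1-yl]butan-2-one
Conditions: Pd(OAc)2 (5 mol %), XPhos (10 mol %), Cs2CO3 (2 equiv), 5 (2 equiv), toluene, 80 °C
Reagents that add atoms: none
Why: Proposed new method: zerovalent palladium inserts into the C–OTf bond of 4, the caesium cyclopropoxide of 5 displaces triflate on palladium, strain-driven β-carbon elimination opens the ring to a β-ketoalkyl–palladium (a ketone homoenolate, so C7', natively the acceptor β-carbon of butan-2-one, arrives as a carbanion and is joined to C6', the former carbonyl carbon of actinol), and C(sp2)–C(sp3) reductive elimination, favoured over β-hydride loss by the bulky biarylphosphine and the crowded tetrasubstituted alkenyl ligand, gives 6; the closest known reaction types are the Pd-catalysed ring-opening cross-coupling of cyclopropanols with aryl halides and the Pd-catalysed coupling of zinc ester homoenolates with enol triflates; C3' (R) is not involved.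

**Step 4**
Reactants: 6 4-[(4R)-4-[(tert-butyldimethylsilyl)oxy]-2,6,6-trimethylcyclohex-1-en-1-yl]butan-2-one
Product: 10 tert-butyl{[(1R)-4-(but-3-yn-1-yl)-3,5,5-trimethylcyclohex-3-en-1-yl]oxy}dimethylsilane, via lithium enolate 7 (not isolated), via enol phosphate 8 (not isolated), via lithium acetylide 9 (not isolated)
Conditions: LiN(i-Pr)2 (1.1 equiv), THF, −78 °C; ClP(O)(OEt)2, −78 °C → rt; LiN(i-Pr)2 (2.3 equiv), −78 °C → rt; aq NH4Cl
Reagents that add atoms: none
Why: Negishi enol phosphate route from a methyl ketone to a terminal alkyne: kinetic deprotonation at CH3, O-phosphorylation, then base-induced β-elimination of diethyl phosphate, the alkyne being held as its lithium acetylide until the quench; no stereo-element is affected.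

**Step 5**
Reactants: 10 tert-butyl{[(1R)-4-(but-3-yn-1-yl)-3,5,5-trimethylcyclohex-3-en-1-yl]oxy}dimethylsilane
Product: 13 (2E)-5-[(4R)-4-[(tert-butyldimethylsilyl)oxy]-2,6,6-trimethylcyclohex-1-en-1-yl]-3-methylpent-2-en-1-ol, via alkenylalane 11 (not isolated), via lithium alanate 12 (not isolated)
Conditions: AlMe3 (2.5 equiv), Cp2ZrCl2 (0.25 equiv), CH2Cl2, 0 °C → rt; evaporate, THF, n-BuLi, −78 °C; (CH2O)n, −78 °C → rt; aq KNaC4H4O6
Reagents that add atoms: trimethylaluminium, C[Al](C)C; paraformaldehyde (as formaldehyde), C=O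
Why: Negishi zirconium-catalysed carboalumination followed by hydroxymethylation of the alanate: Me–Al adds syn across the alkyne with methyl on the internal carbon (C9'), and the C–Al bond is replaced by C–CH2OH with retention, which sets 9'E (>98:2).

**Step 6**
Reactants: 13 (2E)-5-[(4R)-4-[(tert-butyldimethylsilyl)oxy]-2,6,6-trimethylcyclohex-1-en-1-yl]-3-methylpent-2-en-1-ol
Product: 16 [(2E)-5-[(4R)-4-hydroxy-2,6,6-trimethylcyclohex-1-en-1-yl]-3-methylpent-2-en-1-yl]triphenylphosphonium bromide, via allylic bromide 14 (not isolated), via silylated phosphonium bromide 15 (not isolated)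
Conditions: CBr4 (1.1 equiv), PPh3 (1.1 equiv), CH2Cl2, 0 °C; PPh3 (1.3 equiv), rt, 12 h; then MeOH, 48% aq HBr (0.2 equiv), rt; crystallise (CH2Cl2/EtOAc)
Reagents that add atoms: triphenylphosphine, c1ccc(cc1)P(c1ccccc1)c1ccccc1; carbon tetrabromide, BrC(Br)(Br)Br
Why: Appel bromination (SN2, no allyl cation, so 9'E is kept), quaternisation of PPh3 by the primary allylic bromide, then acid-catalysed methanolysis of the silyl ether; C3' is not touched.

**Step 7**
Reactants: 4 (4R)-4-[(tert-butyldimethylsilyl)oxy]-2,6,6-trimethylcyclohex-1-en-1-yl trifluoromethanesulfonate; 17 (2E)-3-methylpent-2-en-4-yn-1-ol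
Product: 18 (2E)-5-[(4R)-4-[(tert-butyldimethylsilyl)oxy]-2,6,6-trimethylcyclohex-1-en-1-yl]-3-methylpent-2-en-4-yn-1-ol
Conditions: Pd(PPh3)4 (5 mol %), CuI (10 mol %), i-Pr2NH, DMF, 50 °C
Reagents that add atoms: none
Why: Sonogashira coupling: oxidative addition of zerovalent palladium to the enol triflate, transmetalation from the copper acetylide and reductive elimination form C6–C7; the E alkene bought in 17 becomes 9E unchanged and the free primary alcohol is tolerated.

**Step 8**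
Reactants: 18 (2E)-5-[(4R)-4-[(tert-butyldimethylsilyl)oxy]-2,6,6-trimethylcyclohex-1-en-1-yl]-3-methylpent-2-en-4-yn-1-ol
Product: 21 [(2E)-5-[(4R)-4-hydroxy-2,6,6-trimethylcyclohex-1-en-1-yl]-3-methylpent-2-en-4-yn-1-yl]triphenylphosphonium bromide, via allylic bromide 19 (not isolated), via silylated phosphonium bromide 20 (not isolated)
Conditions: CBr4 (1.1 equiv), PPh3 (1.1 equiv), CH2Cl2, 0 °C; PPh3 (1.3 equiv), rt, 12 h; then MeOH, 48% aq HBr (0.2 equiv), rt; crystallise (CH2Cl2/EtOAc)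
Reagents that add atoms: triphenylphosphine, c1ccc(cc1)P(c1ccccc1)c1ccccc1; carbon tetrabromide, BrC(Br)(Br)Br
Why: Same Appel bromination, phosphine quaternisation and acidic desilylation as in step 6; both substitutions are SN2 at the primary carbon, so the 9E enyne geometry and C3 (R) are preserved.

**Step 9**
Reactants: 21 [(2E)-5-[(4R)-4-hydroxy-2,6,6-trimethylcyclohex-1-en-1-yl]-3-methylpent-2-en-4-yn-1-yl]triphenylphosphonium bromide; 22 (2E,4E,6E)-2,7-dimethylocta-2,4,6-trienedial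
Product: 24 (2E,4E,6E,8E,10E)-13-[(4R)-4-hydroxy-2,6,6-trimethylcyclohex-1-en-1-yl]-2,7,11-trimethyltrideca-2,4,6,8,10-pentaen-12-ynal, via phosphorus ylide 23 (not isolated)
Conditions: NaOMe, MeOH/CH2Cl2, 0 °C → rt, 21 and base added slowly to 22 (3 equiv); then EtOAc, reflux, dark; SiO2
Reagents that add atoms: none
Why: Wittig olefination of one formyl group of the dialdehyde used in threefold excess (statistical control, excess 22 recovered) forms C11=C12; the hindered 11Z isomer relaxes thermally to 11E, while 9E, which must not be equilibrated, is left alone.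

**Step 10**
Reactants: 16 [(2E)-5-[(4R)-4-hydroxy-2,6,6-trimethylcyclohex-1-en-1-yl]-3-methylpent-2-en-1-yl]triphenylphosphonium bromide; 24 (2E,4E,6E,8E,10E)-13-[(4R)-4-hydroxy-2,6,6-trimethylcyclohex-1-en-1-yl]-2,7,11-trimethyltrideca-2,4,6,8,10-pentaen-12-ynal
Product: 26 (3R,3'R)-7,8-didehydro-7',8'-dihydro-β,β-carotene-3,3'-diol (all-E; CNP0178054.1), via phosphorus ylide 25 (not isolated)
Conditions: NaOMe, MeOH/CH2Cl2, rt; then EtOAc, reflux, dark, no iodine; SiO2, crystallise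
Reagents that add atoms: none
Why: Wittig olefination forms C11'=C12' and completes the C40 chain; 9'E and 9E are carried in unchanged, both C3/C3' (R) centres come from 1, and the hindered 11'Z by-product is isomerised by heat alone because iodine would drive the acetylenic 9E bond toward 9Z.

**Compound list**
1 | (4R,6R)-4-hydroxy-2,2,6-trimethylcyclohexan-1-one (actinol) | O=C1C(C)(C)C[C@H](O)C[C@H]1C | starting material
2 | (4R,6R)-4-[(tert-butyldimethylsilyl)oxy]-2,2,6-trimethylcyclohexan-1-one | O=C1C(C)(C)C[C@H](O[Si](C)(C)C(C)(C)C)C[C@H]1C | intermediate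
3 | lithium (4R)-4-[(tert-butyldimethylsilyl)oxy]-2,6,6-trimethylcyclohex-1-en-1-olate (lithium enolate of 2) | [Li]OC1=C(C)C[C@@H](O[Si](C)(C)C(C)(C)C)CC1(C)C | intermediate
4 | (4R)-4-[(tert-butyldimethylsilyl)oxy]-2,6,6-trimethylcyclohex-1-en-1-yl trifluoromethanesulfonate | CC1=C(OS(=O)(=O)C(F)(F)F)C(C)(C)C[C@H](O[Si](C)(C)C(C)(C)C)C1 | intermediate
5 | 1-methylcyclopropan-1-ol | CC1(O)CC1 | starting material
6 | 4-[(4R)-4-[(tert-butyldimethylsilyl)oxy]-2,6,6-trimethylcyclohex-1-en-1-yl]butan-2-one | CC(=O)CCC1=C(C)C[C@@H](O[Si](C)(C)C(C)(C)C)CC1(C)C | intermediate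
7 | lithium 4-[(4R)-4-[(tert-butyldimethylsilyl)oxy]-2,6,6-trimethylcyclohex-1-en-1-yl]but-1-en-2-olate (kinetic enolate of 6) | [Li]OC(=C)CCC1=C(C)C[C@@H](O[Si](C)(C)C(C)(C)C)CC1(C)C | intermediate
8 | diethyl 4-[(4R)-4-[(tert-butyldimethylsilyl)oxy]-2,6,6-trimethylcyclohex-1-en-1-yl]but-1-en-2-yl phosphate | C=C(OP(=O)(OCC)OCC)CCC1=C(C)C[C@@H](O[Si](C)(C)C(C)(C)C)CC1(C)C | intermediate
9 | lithium acetylide of 10: {4-[(4R)-4-[(tert-butyldimethylsilyl)oxy]-2,6,6-trimethylcyclohex-1-en-1-yl]but-1-yn-1-yl}lithium | [Li]C#CCCC1=C(C)C[C@@H](O[Si](C)(C)C(C)(C)C)CC1(C)C | intermediate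
10 | tert-butyl{[(1R)-4-(but-3-yn-1-yl)-3,5,5-trimethylcyclohex-3-en-1-yl]oxy}dimethylsilane | C#CCCC1=C(C)C[C@@H](O[Si](C)(C)C(C)(C)C)CC1(C)C | intermediate
11 | {(1E)-4-[(4R)-4-[(tert-butyldimethylsilyl)oxy]-2,6,6-trimethylcyclohex-1-en-1-yl]-2-methylbut-1-en-1-yl}dimethylalane | C[Al](C)/C=C(\C)CCC1=C(C)C[C@@H](O[Si](C)(C)C(C)(C)C)CC1(C)C | intermediate
12 | lithium butyl{(1E)-4-[(4R)-4-[(tert-butyldimethylsilyl)oxy]-2,6,6-trimethylcyclohex-1-en-1-yl]-2-methylbut-1-en-1-yl}dimethylalanate | [Li+].CCCC[Al-](C)(C)/C=C(\C)CCC1=C(C)C[C@@H](O[Si](C)(C)C(C)(C)C)CC1(C)C | intermediate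
13 | (2E)-5-[(4R)-4-[(tert-butyldimethylsilyl)oxy]-2,6,6-trimethylcyclohex-1-en-1-yl]-3-methylpent-2-en-1-ol | OC/C=C(\C)CCC1=C(C)C[C@@H](O[Si](C)(C)C(C)(C)C)CC1(C)C | intermediate
14 | (2E)-5-[(4R)-4-[(tert-butyldimethylsilyl)oxy]-2,6,6-trimethylcyclohex-1-en-1-yl]-3-methylpent-2-en-1-yl bromide | BrC/C=C(\C)CCC1=C(C)C[C@@H](O[Si](C)(C)C(C)(C)C)CC1(C)C | intermediate
15 | [(2E)-5-[(4R)-4-[(tert-butyldimethylsilyl)oxy]-2,6,6-trimethylcyclohex-1-en-1-yl]-3-methylpent-2-en-1-yl]triphenylphosphonium bromide | [Br-].c1ccc(cc1)[P+](c1ccccc1)(c1ccccc1)C/C=C(\C)CCC1=C(C)C[C@@H](O[Si](C)(C)C(C)(C)C)CC1(C)C | intermediate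
16 | [(2E)-5-[(4R)-4-hydroxy-2,6,6-trimethylcyclohex-1-en-1-yl]-3-methylpent-2-en-1-yl]triphenylphosphonium bromide | [Br-].c1ccc(cc1)[P+](c1ccccc1)(c1ccccc1)C/C=C(\C)CCC1=C(C)C[C@@H](O)CC1(C)C | intermediate
17 | (2E)-3-methylpent-2-en-4-yn-1-ol | C#C/C(C)=C/CO | starting material
18 | (2E)-5-[(4R)-4-[(tert-butyldimethylsilyl)oxy]-2,6,6-trimethylcyclohex-1-en-1-yl]-3-methylpent-2-en-4-yn-1-ol | CC1=C(C#C/C(C)=C/CO)C(C)(C)C[C@H](O[Si](C)(C)C(C)(C)C)C1 | intermediate
19 | (2E)-5-[(4R)-4-[(tert-butyldimethylsilyl)oxy]-2,6,6-trimethylcyclohex-1-en-1-yl]-3-methylpent-2-en-4-yn-1-yl bromide | CC1=C(C#C/C(C)=C/CBr)C(C)(C)C[C@H](O[Si](C)(C)C(C)(C)C)C1 | intermediate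
20 | [(2E)-5-[(4R)-4-[(tert-butyldimethylsilyl)oxy]-2,6,6-trimethylcyclohex-1-en-1-yl]-3-methylpent-2-en-4-yn-1-yl]triphenylphosphonium bromide | [Br-].CC1=C(C#C/C(C)=C/C[P+](c2ccccc2)(c2ccccc2)c2ccccc2)C(C)(C)C[C@H](O[Si](C)(C)C(C)(C)C)C1 | intermediate
21 | [(2E)-5-[(4R)-4-hydroxy-2,6,6-trimethylcyclohex-1-en-1-yl]-3-methylpent-2-en-4-yn-1-yl]triphenylphosphonium bromide | [Br-].CC1=C(C#C/C(C)=C/C[P+](c2ccccc2)(c2ccccc2)c2ccccc2)C(C)(C)C[C@H](O)C1 | intermediate
22 | (2E,4E,6E)-2,7-dimethylocta-2,4,6-trienedial (C10 dialdehyde) | O=C/C(C)=C/C=C/C=C(C)/C=O | starting material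
23 | {(2E)-5-[(4R)-4-hydroxy-2,6,6-trimethylcyclohex-1-en-1-yl]-3-methylpent-2-en-4-yn-1-ylidene}triphenylphosphorane (ylide of 21) | CC1=C(C#C/C(C)=C/C=P(c2ccccc2)(c2ccccc2)c2ccccc2)C(C)(C)C[C@H](O)C1 | intermediate
24 | (2E,4E,6E,8E,10E)-13-[(4R)-4-hydroxy-2,6,6-trimethylcyclohex-1-en-1-yl]-2,7,11-trimethyltrideca-2,4,6,8,10-pentaen-12-ynal | CC1=C(C#C/C(C)=C/C=C/C(C)=C/C=C/C=C(C)/C=O)C(C)(C)C[C@H](O)C1 | intermediate
25 | {(2E)-5-[(4R)-4-hydroxy-2,6,6-trimethylcyclohex-1-en-1-yl]-3-methylpent-2-en-1-ylidene}triphenylphosphorane (ylide of 16) | c1ccc(cc1)P(c1ccccc1)(c1ccccc1)=C/C=C(\C)CCC1=C(C)C[C@@H](O)CC1(C)C | intermediate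
26 | (3R,3'R)-7,8-didehydro-7',8'-dihydro-β,β-carotene-3,3'-diol, all-E (CNP0178054.1) | CC1=C(C#C/C(C)=C/C=C/C(C)=C/C=C/C=C(C)/C=C/C=C(\C)CCC2=C(C)C[C@@H](O)CC2(C)C)C(C)(C)C[C@H](O)C1 | target

**Step count**
Total: 10 steps. Longest linear sequence: 7 steps (1, 2, 3, 4, 5, 6, 10); the other branch is 1, 2, 7, 8, 9, 10.

**Three steps most likely to fail**

Step 3. The coupling is new on a tetrasubstituted enol triflate; β-hydride loss to methyl vinyl ketone or simple ring-opening of 5 to butan-2-one may win. The fallback sets out from 4 and comes back at 6. Zinc dust (LiCl, THF, 40 °C) is inserted into purchased 2-(2-bromoethyl)-2-methyl-1,3-dioxolane to give [2-(2-methyl-1,3-dioxolan-2-yl)ethyl]zinc bromide F1, a preformed acetal-masked ketone homoenolate. Negishi coupling of this reagent with 4 (Pd(OAc)2, SPhos, THF/NMP, 50 °C) gives the ketal 2-methyl-2-{2-[(4R)-4-[(tert-butyldimethylsilyl)oxy]-2,6,6-trimethylcyclohex-1-en-1-yl]ethyl}-1,3-dioxolane F2. Pyridinium p-toluenesulfonate in wet acetone at 40 °C then releases 6 with the silyl ether intact.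

Step 4. Kinetic enolisation may not be fully regioselective, and the elimination may give some allene. The fallback sets out from 6 and comes back at 13, bypassing steps 4 and 5. Horner–Wadsworth–Emmons olefination of 6 with triethyl phosphonoacetate (NaH, THF, 0 °C → reflux) gives ethyl (2E)-5-[(4R)-4-[(tert-butyldimethylsilyl)oxy]-2,6,6-trimethylcyclohex-1-en-1-yl]-3-methylpent-2-enoate F3, together with about one fifth of its 2Z isomer F4, which is removed on silica. Reduction of the E ester with i-Bu2AlH (CH2Cl2, −78 °C) gives 13.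

Step 10. The non-conjugated allyl ylide 25 may give a stubborn 11'E/11'Z mixture or a low yield with the hydroxy polyenal. The fallback sets out from 13 and comes back at 26. The Appel bromination is run alone and bromide 14 is isolated. A Michaelis–Arbuzov reaction with P(OEt)3 (neat, 110 °C) gives diethyl [(2E)-5-[(4R)-4-[(tert-butyldimethylsilyl)oxy]-2,6,6-trimethylcyclohex-1-en-1-yl]-3-methylpent-2-en-1-yl]phosphonate F5. Horner–Wadsworth–Emmons olefination of 24 with its anion (NaN(SiMe3)2, 2.2 equiv, THF, −78 °C → rt; one equivalent is taken by the C3 hydroxyl of 24) builds C11'=C12' E-selectively and gives (3R,3'R)-3'-O-(tert-butyldimethylsilyl)-7,8-didehydro-7',8'-dihydro-β,β-carotene-3,3'-diol F6. Bu4NF (THF, rt) then gives 26.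

**Further compounds**
F1 | step 3 | [2-(2-methyl-1,3-dioxolan-2-yl)ethyl]zinc bromide | CC1(CC[Zn]Br)OCCO1
F2 | step 3 | 2-methyl-2-{2-[(4R)-4-[(tert-butyldimethylsilyl)oxy]-2,6,6-trimethylcyclohex-1-en-1-yl]ethyl}-1,3-dioxolane | CC1(CCC2=C(C)C[C@@H](O[Si](C)(C)C(C)(C)C)CC2(C)C)OCCO1
F3 | step 4 | ethyl (2E)-5-[(4R)-4-[(tert-butyldimethylsilyl)oxy]-2,6,6-trimethylcyclohex-1-en-1-yl]-3-methylpent-2-enoate | CCOC(=O)/C=C(\C)CCC1=C(C)C[C@@H](O[Si](C)(C)C(C)(C)C)CC1(C)C
F4 | step 4 | ethyl (2Z)-5-[(4R)-4-[(tert-butyldimethylsilyl)oxy]-2,6,6-trimethylcyclohex-1-en-1-yl]-3-methylpent-2-enoate | CCOC(=O)/C=C(/C)CCC1=C(C)C[C@@H](O[Si](C)(C)C(C)(C)C)CC1(C)C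
F5 | step 10 | diethyl [(2E)-5-[(4R)-4-[(tert-butyldimethylsilyl)oxy]-2,6,6-trimethylcyclohex-1-en-1-yl]-3-methylpent-2-en-1-yl]phosphonate | CCOP(=O)(OCC)C/C=C(\C)CCC1=C(C)C[C@@H](O[Si](C)(C)C(C)(C)C)CC1(C)C
F6 | step 10 | (3R,3'R)-3'-O-(tert-butyldimethylsilyl)-7,8-didehydro-7',8'-dihydro-β,β-carotene-3,3'-diol | CC1=C(C#C/C(C)=C/C=C/C(C)=C/C=C/C=C(C)/C=C/C=C(\C)CCC2=C(C)C[C@@H](O[Si](C)(C)C(C)(C)C)CC2(C)C)C(C)(C)C[C@H](O)C1
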